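**Plan**
1. Numbering: ring A is C1 (CH3), C2 (alkyne C8≡C9–aryl), C3 (quinone methide carbon C7), C4 (4-hydroxyphenyl), C5–H, C6–H.
2. Enabling feature: C5–H/C6–H form a bare two-carbon edge (one unsubstituted alkyne), and the exocyclic carbons C8 and C7 sit on the adjacent ring carbons C2 and C3. They can therefore be joined as an ester C8(=O)–O–C7 that holds the alkynes C1≡C2 and C3≡C4 as a 1,6-diyne.
3. Cuts, from the target backwards: the quinone methide and one C7–aryl bond (carbinol from a ketone and an aryllithium), C9–aryl (Sonogashira), C8≡C9 (one-carbon homologation of a lactol), then C2–C3, C1–C6 and C4–C5 together in a (2+2+2) cycloaddition, then the ester C8–O bond and the C7–alkynyl bond.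
4. Forward order: acetylide addition and esterification assemble the chain; one rhodium-catalysed step closes ring A and the five-membered lactone together; the lactone is then opened and C8 and C7 are elaborated to the arylalkyne and the quinone methide. All four anisyl rings are bought.
5. Stereochemistry: the target has no stereocentre. C7 is a racemic carbinol centre from step 1 to step 6 and becomes trigonal in step 7, so nothing needs to be controlled.

Key step: step 3

Remark: the four phenolic oxygens are carried as methyl ethers, because every anisole building block is commercial and the ethers survive all steps before the last.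

**Step 1**
Reactants: 1 4-ethynylanisole; 2 4-methoxybenzaldehyde
Product: 4 rac-1,3-bis(4-methoxyphenyl)prop-2-yn-1-ol, via lithium (4-methoxyphenyl)acetylide 3 (not isolated)
Conditions: n-BuLi, THF, −78 °C; then 2, −78 to 0 °C; then H2O
Reagents that add atoms: none
Why: 1,2-addition of a lithium acetylide to a non-enolisable aromatic aldehyde forms the C7–C3 bond cleanly; the new C7 stereocentre is formed racemic, which is acceptable because it is erased in step 7.

**Step 2**
Reactants: 4 rac-1,3-bis(4-methoxyphenyl)prop-2-yn-1-ol; 5 but-2-ynoic acid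
Product: 6 rac-1,3-bis(4-methoxyphenyl)prop-2-yn-1-yl but-2-ynoate
Conditions: DCC, DMAP (5 mol %), CH2Cl2, −20 to 0 °C
Reagents that add atoms: none
Why: Steglich esterification builds the C8(=O)–O–C7 bridge under neutral conditions that do not ionise the benzylic-propargylic C–O bond, and the low temperature with little DMAP should suppress ynoate-to-allenoate isomerisation and amine conjugate addition.

**Step 3**
Reactants: 6 rac-1,3-bis(4-methoxyphenyl)prop-2-yn-1-yl but-2-ynoate; 7 acetylene
Product: 8 rac-3,4-bis(4-methoxyphenyl)-7-methyl-2-benzofuran-1(3H)-one (3,4-bis(4-methoxyphenyl)-7-methylphthalide)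
Conditions: RhCl(PPh3)3 (10 mol %), acetylene (1 atm), toluene, 60 °C, 6 added slowly
Reagents that add atoms: none
Why: Loss of a phosphine lets monovalent rhodium bind both alkynes of 6, and oxidative cyclisation joins the two inner alkyne carbons (C2–C3) to give a bicyclic rhodacyclopentadiene of trivalent rhodium whose metal-bound carbons are C1 and C4; acetylene then coordinates, inserts into one Rh–C bond, and reductive elimination makes the last bond, so that C1–C6 and C4–C5 are both formed and the catalyst is released. The closest known reaction type is the RhCl(PPh3)3-catalysed crossed (2+2+2) alkyne cyclotrimerisation of ester-bridged 1,6-diynes with acetylene, which gives phthalides. The five-membered lactone (C2, C8, O, C7, C3) closes in the oxidative cyclisation by C2–C3 bond formation across the ester bridge, and six-membered ring A closes by insertion and reductive elimination from four diyne carbons and the two acetylene carbons, emerging aromatic. No stereocentre is created, and racemic C7 is a spectator. The step needs cross-selectivity over diyne self-trimerisation and a single substitution pattern: the bridge fixes which alkyne carbons meet and acetylene is symmetric, so only the 1,2,3,4-pattern can form, while the methyl and aryl caps on both diyne termini, the slow addition of 6 and a solution saturated with acetylene should keep a second diyne out of the rhodacycle.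

**Step 4**
Reactants: 8 rac-3,4-bis(4-methoxyphenyl)-7-methyl-2-benzofuran-1(3H)-one
Product: 9 3,4-bis(4-methoxyphenyl)-7-methyl-1,3-dihydro-2-benzofuran-1-ol (racemic lactol, mixture of epimers at C8)
Conditions: iBu2AlH (1.1 equiv), CH2Cl2, −78 °C; then aq. potassium sodium tartrate
Reagents that add atoms: none
Why: Partial reduction of a lactone to a lactol with iBu2AlH stops at the tetrahedral aluminium hemiacetal at −78 °C, and the aryl ethers are inert; the new hemiacetal centre at C8 is uncontrolled and irrelevant because it is consumed in step 5.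

**Step 5**
Reactants: 9 3,4-bis(4-methoxyphenyl)-7-methyl-1,3-dihydro-2-benzofuran-1-ol
Product: 11 rac-[2-ethynyl-6-(4-methoxyphenyl)-3-methylphenyl](4-methoxyphenyl)methanol, via hydroxy aldehyde 10 (not isolated)
Conditions: dimethyl (1-diazo-2-oxopropyl)phosphonate, K2CO3, MeOH, 0 °C to rt
Reagents that add atoms: dimethyl (1-diazo-2-oxopropyl)phosphonate, CC(=O)C(=[N+]=[N-])P(=O)(OC)OC
Why: Seyferth–Gilbert homologation in its Ohira–Bestmann form acts on the open-chain aldehyde tautomer 10 of the lactol, and the alkylidene carbene from an aryl aldehyde rearranges by fast 1,2-hydrogen shift to the terminal alkyne C8≡C9–H under base mild enough to leave the benzhydrol untouched.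

**Step 6**
Reactants: 11 rac-[2-ethynyl-6-(4-methoxyphenyl)-3-methylphenyl](4-methoxyphenyl)methanol; 12 4-iodoanisole
Product: 13 rac-{6-(4-methoxyphenyl)-2-[(4-methoxyphenyl)ethynyl]-3-methylphenyl}(4-methoxyphenyl)methanol
Conditions: PdCl2(PPh3)2 (3 mol %), CuI (6 mol %), Et3N, THF, rt
Reagents that add atoms: none
Why: Sonogashira coupling (zerovalent palladium formed in the flask inserts into the C–I bond, the copper acetylide of 11 transmetalates, reductive elimination forms C9–aryl) runs at room temperature with an aryl iodide, where the free benzylic hydroxyl should not add to the alkyne.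

**Step 7**
Reactants: 13 rac-{6-(4-methoxyphenyl)-2-[(4-methoxyphenyl)ethynyl]-3-methylphenyl}(4-methoxyphenyl)methanol
Product: 14 {6-(4-methoxyphenyl)-2-[(4-methoxyphenyl)ethynyl]-3-methylphenyl}(4-methoxyphenyl)methanone
Conditions: Dess–Martin periodinane, pyridine, CH2Cl2, 0 °C to rt
Reagents that add atoms: none
Why: Dess–Martin oxidation of a secondary diaryl carbinol to the diaryl ketone needs neither metal nor strong acid, pyridine buffers the acetic acid so the ionisable benzhydrol and the alkyne are spared, and the C7 stereocentre disappears here.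

**Step 8**
Reactants: 14 {6-(4-methoxyphenyl)-2-[(4-methoxyphenyl)ethynyl]-3-methylphenyl}(4-methoxyphenyl)methanone; 15 4-bromoanisole
Product: 17 {6-(4-methoxyphenyl)-2-[(4-methoxyphenyl)ethynyl]-3-methylphenyl}bis(4-methoxyphenyl)methanol, via 4-methoxyphenyllithium 16 (not isolated)
Conditions: 15, n-BuLi, THF, −78 °C; then 14, −78 to 0 °C; then H2O
Reagents that add atoms: none
Why: Bromine–lithium exchange followed by 1,2-addition of the small, reactive aryllithium to a non-enolisable diaryl ketone should overcome the two ortho substituents, and a cold quench keeps the lithium alkoxide from adding to the neighbouring alkyne.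

**Step 9**
Reactants: 17 {6-(4-methoxyphenyl)-2-[(4-methoxyphenyl)ethynyl]-3-methylphenyl}bis(4-methoxyphenyl)methanol
Product: 19 selaginellin U, via tetraphenolic carbinol 18 (not isolated)
Conditions: BBr3 (10 equiv), CH2Cl2, −78 to 0 °C; then H2O
Reagents that add atoms: none
Why: BBr3 cleavage of the four aryl methyl ethers (boron binds each ether oxygen and bromide removes the methyl group) is followed on aqueous work-up by spontaneous loss of water from the carbinol 18, whose para-hydroxyphenyl groups make dehydration to the conjugated para-quinone methide (fuchsone formation) favourable, while the low temperature should spare the diarylalkyne.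

**Compound list**
1 | 4-ethynylanisole | C#Cc1ccc(OC)cc1 | starting material
2 | 4-methoxybenzaldehyde | COc1ccc(C=O)cc1 | starting material
3 | lithium (4-methoxyphenyl)acetylide (formed in the flask, not isolated) | [Li]C#Cc1ccc(OC)cc1 | intermediate
4 | rac-1,3-bis(4-methoxyphenyl)prop-2-yn-1-ol | COc1ccc(C#CC(O)c2ccc(OC)cc2)cc1 | intermediate
5 | but-2-ynoic acid | CC#CC(=O)O | starting material
6 | rac-1,3-bis(4-methoxyphenyl)prop-2-yn-1-yl but-2-ynoate | CC#CC(=O)OC(C#Cc1ccc(OC)cc1)c1ccc(OC)cc1 | intermediate
7 | acetylene | C#C | starting material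
8 | rac-3,4-bis(4-methoxyphenyl)-7-methyl-2-benzofuran-1(3H)-one | Cc1ccc(-c2ccc(OC)cc2)c2c1C(=O)OC2c1ccc(OC)cc1 | intermediate
9 | 3,4-bis(4-methoxyphenyl)-7-methyl-1,3-dihydro-2-benzofuran-1-ol (racemic, mixture of C8 epimers) | Cc1ccc(-c2ccc(OC)cc2)c2c1C(O)OC2c1ccc(OC)cc1 | intermediate
10 | rac-2-[hydroxy(4-methoxyphenyl)methyl]-3-(4-methoxyphenyl)-6-methylbenzaldehyde (open form of 9, not isolated) | O=Cc1c(C)ccc(-c2ccc(OC)cc2)c1C(O)c1ccc(OC)cc1 | intermediate
11 | rac-[2-ethynyl-6-(4-methoxyphenyl)-3-methylphenyl](4-methoxyphenyl)methanol | C#Cc1c(C)ccc(-c2ccc(OC)cc2)c1C(O)c1ccc(OC)cc1 | intermediate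
12 | 4-iodoanisole | COc1ccc(I)cc1 | starting material
13 | rac-{6-(4-methoxyphenyl)-2-[(4-methoxyphenyl)ethynyl]-3-methylphenyl}(4-methoxyphenyl)methanol | COc1ccc(C#Cc2c(C)ccc(-c3ccc(OC)cc3)c2C(O)c2ccc(OC)cc2)cc1 | intermediate
14 | {6-(4-methoxyphenyl)-2-[(4-methoxyphenyl)ethynyl]-3-methylphenyl}(4-methoxyphenyl)methanone | COc1ccc(C#Cc2c(C)ccc(-c3ccc(OC)cc3)c2C(=O)c2ccc(OC)cc2)cc1 | intermediate
15 | 4-bromoanisole | COc1ccc(Br)cc1 | starting material
16 | 4-methoxyphenyllithium (formed in the flask, not isolated) | [Li]c1ccc(OC)cc1 | intermediate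
17 | {6-(4-methoxyphenyl)-2-[(4-methoxyphenyl)ethynyl]-3-methylphenyl}bis(4-methoxyphenyl)methanol | COc1ccc(C#Cc2c(C)ccc(-c3ccc(OC)cc3)c2C(O)(c2ccc(OC)cc2)c2ccc(OC)cc2)cc1 | intermediate
18 | {6-(4-hydroxyphenyl)-2-[(4-hydroxyphenyl)ethynyl]-3-methylphenyl}bis(4-hydroxyphenyl)methanol (not isolated) | Cc1ccc(-c2ccc(O)cc2)c(C(O)(c2ccc(O)cc2)c2ccc(O)cc2)c1C#Cc1ccc(O)cc1 | intermediate
19 | selaginellin U, 4-[(4-hydroxyphenyl){4'-hydroxy-3-[(4-hydroxyphenyl)ethynyl]-4-methylbiphenyl-2-yl}methylidene]cyclohexa-2,5-dien-1-one | Cc1ccc(-c2ccc(O)cc2)c(C(=C2C=CC(=O)C=C2)c2ccc(O)cc2)c1C#Cc1ccc(O)cc1 | target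

**Step count**
Total: 9 steps. Longest linear sequence: 9 steps (from 1 and 2 to 19); 5, 7, 12 and 15 enter as purchased reagents.

**Steps most likely to fail**

Step 3. The ester bridge prefers the extended conformation and both alkynes are internal, so oxidative cyclisation may be slow. The rhodium may then be consumed by acetylene oligomerisation or diyne self-coupling, and prolonged heating may ionise the doubly activated propargylic C–O bond. The fallback replaces the gas with a liquid alkene that serves as an acetylene equivalent, and uses a more active cationic catalyst. Setting out from 6, the cationic monovalent rhodium complex formed from [Rh(cod)2]BF4 and rac-BINAP in (CH2Cl)2 with excess vinyl acetate should effect a diyne–alkene (2+2+2) cycloaddition. This gives the cyclohexadienyl acetate 3,4-bis(4-methoxyphenyl)-7-methyl-1-oxo-1,3,5,6-tetrahydro-2-benzofuran-5-yl acetate F1 (drawn with the acetate on C5; the orientation of the alkene is immaterial because elimination erases it). F1 loses acetic acid in the flask and aromatises to 8, where the route resumes at step 4.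

Step 5. The aldehyde is flanked by the C1 methyl group and the C3 carbinol, so the lactol may open too little. The diazophosphonate anion may then decompose before it adds, and the alkoxide may re-close. The fallback removes the hydroxyl that locks the aldehyde as a hemiacetal by raising C7 to the ketone first. Setting out from 8, LiAlH4 in THF at 0 °C should give the diol rac-[2-(hydroxymethyl)-6-(4-methoxyphenyl)-3-methylphenyl](4-methoxyphenyl)methanol F2. A Swern oxidation ((COCl)2, DMSO, Et3N, −78 °C) is chosen because both alcohols are activated before base is added, so no lactol can form and be oxidised back to 8. It should give the keto aldehyde 2-(4-methoxybenzoyl)-3-(4-methoxyphenyl)-6-methylbenzaldehyde F3. The Ohira–Bestmann reagent (K2CO3, MeOH) then meets a free aldehyde and, the diaryl ketone being inert to it, should give the ethynyl ketone [2-ethynyl-6-(4-methoxyphenyl)-3-methylphenyl](4-methoxyphenyl)methanone F4. Sonogashira coupling of F4 with 12 under the conditions of step 6 should give 14, where the route resumes at step 8.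

Step 9. Under BBr3 the triaryl carbinol ionises to a trityl cation. This cation may be captured by the ortho carbon of the neighbouring C4 aryl ring (Friedel–Crafts closure to a 9,9-diarylfluorene), and cleavage of four ethers on a cationic borate aggregate may stall. The fallback moves the demethylation to the ketone stage, where no cation can form, and finishes with fluoride-labile silyl ethers. Setting out from 14, BBr3 in CH2Cl2 should give the triphenolic ketone {6-(4-hydroxyphenyl)-2-[(4-hydroxyphenyl)ethynyl]-3-methylphenyl}(4-hydroxyphenyl)methanone F5. TBSCl and imidazole in DMF should give the tris(silyl ether) ketone {6-[4-(tert-butyldimethylsilyloxy)phenyl]-2-{[4-(tert-butyldimethylsilyloxy)phenyl]ethynyl}-3-methylphenyl}[4-(tert-butyldimethylsilyloxy)phenyl]methanone F6. Commercial (4-bromophenoxy)(tert-butyl)dimethylsilane and n-BuLi in THF at −78 °C give 4-(tert-butyldimethylsilyloxy)phenyllithium F7 in the flask. Its addition to F6 should give the tetrakis(silyl ether) carbinol {6-[4-(tert-butyldimethylsilyloxy)phenyl]-2-{[4-(tert-butyldimethylsilyloxy)phenyl]ethynyl}-3-methylphenyl}bis[4-(tert-butyldimethylsilyloxy)phenyl]methanol F8. Tetrabutylammonium fluoride in THF followed by acetic acid should give 18, which dehydrates to 19 as in step 9.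

**Further compounds**
F1 | step 3 | 3,4-bis(4-methoxyphenyl)-7-methyl-1-oxo-1,3,5,6-tetrahydro-2-benzofuran-5-yl acetate (mixture of diastereomers, racemic) | CC1=C2C(=O)OC(c3ccc(OC)cc3)C2=C(c2ccc(OC)cc2)C(OC(C)=O)C1
F2 | step 5 | rac-[2-(hydroxymethyl)-6-(4-methoxyphenyl)-3-methylphenyl](4-methoxyphenyl)methanol | OCc1c(C)ccc(-c2ccc(OC)cc2)c1C(O)c1ccc(OC)cc1
F3 | step 5 | 2-(4-methoxybenzoyl)-3-(4-methoxyphenyl)-6-methylbenzaldehyde | O=Cc1c(C)ccc(-c2ccc(OC)cc2)c1C(=O)c1ccc(OC)cc1
F4 | step 5 | [2-ethynyl-6-(4-methoxyphenyl)-3-methylphenyl](4-methoxyphenyl)methanone | C#Cc1c(C)ccc(-c2ccc(OC)cc2)c1C(=O)c1ccc(OC)cc1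
F5 | step 9 | {6-(4-hydroxyphenyl)-2-[(4-hydroxyphenyl)ethynyl]-3-methylphenyl}(4-hydroxyphenyl)methanone | Cc1ccc(-c2ccc(O)cc2)c(C(=O)c2ccc(O)cc2)c1C#Cc1ccc(O)cc1
F6 | step 9 | {6-[4-(tert-butyldimethylsilyloxy)phenyl]-2-{[4-(tert-butyldimethylsilyloxy)phenyl]ethynyl}-3-methylphenyl}[4-(tert-butyldimethylsilyloxy)phenyl]methanone | Cc1ccc(-c2ccc(O[Si](C)(C)C(C)(C)C)cc2)c(C(=O)c2ccc(O[Si](C)(C)C(C)(C)C)cc2)c1C#Cc1ccc(O[Si](C)(C)C(C)(C)C)cc1
F7 | step 9 | 4-(tert-butyldimethylsilyloxy)phenyllithium | [Li]c1ccc(O[Si](C)(C)C(C)(C)C)cc1
F8 | step 9 | {6-[4-(tert-butyldimethylsilyloxy)phenyl]-2-{[4-(tert-butyldimethylsilyloxy)phenyl]ethynyl}-3-methylphenyl}bis[4-(tert-butyldimethylsilyloxy)phenyl]methanol | Cc1ccc(-c2ccc(O[Si](C)(C)C(C)(C)C)cc2)c(C(O)(c2ccc(O[Si](C)(C)C(C)(C)C)cc2)c2ccc(O[Si](C)(C)C(C)(C)C)cc2)c1C#Cc1ccc(O[Si](C)(C)C(C)(C)C)cc1
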